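I start from slowness: Z is taken up faster than Z.Q falls back, and the mixture of Z.Q and G shifts afterwards, so I count how many lifetimes of that later shift each set-up gets.

    Z + Q ⇌ G (K1 = 19 L mol⁻¹, k1 = 2.0 L mol⁻¹ min⁻¹)
    Z + Q ⇌ Z.Q (K2 = 4.9 L mol⁻¹, k2 = 4.3 L mol⁻¹ min⁻¹)
    Q + E ⇌ Q.E, settled at all times (K3 = 1.5 L mol⁻¹)
    Z.Q + E ⇌ G + E, rate k4*[E]*[Z.Q] forward; the back reaction follows from the equilibrium constant (k4 = 39 L mol⁻¹ min⁻¹)

| setting | alpha | gamma | epsilon | eta |
|---|---|---|---|---|
| Z | 0.25 M | 0.25 M | 0.25 M | 0.25 M |
| Q | 1.25 M | 1.25 M | 1.25 M | 1.25 M |
| E | 2.8 mM | 2.8 mM | 2.8 mM | 2.8 mM |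
| remark | one stirred flow tank at steady state, fed with the mixture as stated, mean residence time 10 min | a single well-mixed tank run continuously and read at steady state, 100 min in it on average | plug flow through a tube for 10 min, no back-mixing | everything together in a closed stirred flask, run for 10 min |
| time |  |  | 10 min | 10 min |

- the set-up with the highest share of Z.Q in all that became Z.Q or G, at the outlet or at the end ("none" if the first two lie within 2 percentage points) (alpha / gamma / epsilon / eta / none)
- share of Z.Q in all that became Z.Q or G, at the outlet or at the end, alpha
- share of Z.Q in all that became Z.Q or G, at the outlet or at the end, gamma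
- share of Z.Q in all that became Z.Q or G, at the outlet or at the end, epsilon
- share of Z.Q in all that became Z.Q or G, at the outlet or at the end, eta

- the stated concentrations are those of everything mixed, before any reaction; amounts are the same in each set-up
- run time (epsilon): 10 min

Two extremes can be done in the head. If nothing runs back and the step catalysed by E is left aside, Z splits by its two rate constants and Z.Q is 68.3% of the products (kinetic control). At full balance the equilibrium constants give 20.5% (thermodynamic control). Between them the share slides down from the first towards the second.

How far it slides is my own reckoning. Z.Q falls back to Z and Q at 0.878 min⁻¹, and 31.7% of the freed Z goes on to G. G falls back at 0.105 min⁻¹, and 68.3% of that Z goes on to Z.Q. With Q near 1.00 M, Q.E leaves 1.12 mM of free E, so the catalysed step runs at 0.0437 min⁻¹ forward and 0.0113 min⁻¹ back.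

Adding these routes gives the slow rate, the constant at which the share's excess over balance shrinks: 0.405 min⁻¹. Its lifetime of 2.47 min is far longer than the 0.127 min that Z lasts by its two forward steps with Q as charged, so I treat Z as passing through.

With the count n as slow rate times time, I let the excess shrink by exp(−n) in the tube and the closed flask, and by 1/(1+n) in a tank. That gives me 30.0% for alpha, 21.7% for gamma, and 21.3% for epsilon and eta, so alpha leads.

The forecast names alpha, with 30% for alpha, 21.7% for gamma, and 21.7% for epsilon and 21.7% for eta, which is above my figure for those two. It says: “Tube and flask behave identically, since both are batch-like.”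

The simulation gives alpha as best, with alpha 30.0%, gamma 21.7%, epsilon 21.5% and eta 21.5%. At the end of eta, Z.Q stands at 20.7% of the Z charged, G at 75.2% and Z at 4.11%. With the way back from G to Z + Q struck out, my slow rate drops to 0.334 min⁻¹, and my balance share to 3.38%. The tank rule then gives 18.3%, and alpha so changed reads 18.3%.

The numbers were set for the occasion; no experiment stands behind them.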